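At early times the runs give one number, the feed of starting material into target: spring's first reading, 17.3% at 0.250 h, makes a pseudo-first-order constant of 0.760 /h. Noon's first reading makes 0.591 /h, so, as these two readings stand, this feed goes as [coupling partner] to the power 0.618.

| flask | starting material | coupling partner | remark | time |
|---|---|---|---|---|
| noon | 0.93 M | 1.2 M | run made earlier |  |
| spring | 0.93 M | 1.8 M | run made earlier |  |
| midnight | 0.86 M | 0.93 M | run made earlier |  |
| Saturday's | 0.93 M | 3.00 M |  | 6.0 h |
| Monday's | 0.50 M | 0.930 M |  | 6.0 h |
| Sunday's | 0.93 M | 0.930 M |  | 6.0 h |
| Friday's | 0.50 M | 3.00 M |  | 6.0 h |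

| noon: time / h | noon: target / % | spring: time / h | spring: target / % | midnight: time / h | midnight: target / % |
|---|---|---|---|---|---|
| 0.667 | 32.6 | 0.250 | 17.3 | 0.667 | 28.7 |
| 1.33 | 52.1 | 0.833 | 43.3 | 1.33 | 47.0 |
| 2.00 | 58.5 | 1.33 | 54.7 | 2.00 | 54.1 |
| 2.50 | 65.3 | 2.00 | 64.0 | 2.50 | 60.7 |
| 3.00 | 68.6 | 3.00 | 71.6 | 3.00 | 63.7 |

(each reading ± 1 percentage point)

- a reading or a percentage of target counts all its forms, free or not

1. the flasks by amount of target, in percent of the starting material charged, highest first, at 6.0 h (Saturday's / Monday's / Sunday's / Friday's)
2. the amount of target, in percent of the starting material charged of the flask you put first, at 6.0 h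
3. the amount of target, in percent of the starting material charged of the flask you put last, at 6.0 h

I follow one molecule past two forks: it must become target, and then target must survive. An unslowed feed puts 89.8% into spring at 3.00 h, but the reading is 71.6%. In one extreme version, that shortfall is a slowing feed and target stays. In the other, the feed holds and the shortfall is target lost in step with [coupling partner]. A molecule then has an average age of about 1.68 h and survives with chance 79.8%, which gives the ceiling loss constant 0.0746 /M/h, with target lifetime 1/(constant × [coupling partner]). I do not split the shortfall between the two, so I expect each flask between the extremes.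

At 3.00 M the lifetime is 4.47 h, shorter than the 6.0 h asked; at 0.930 M it is 14.4 h, longer. I therefore expect Friday's and Saturday's between 32.3% and 99.8%, Monday's and Sunday's between 72.0% and 95.2%. Converting its charge of starting material takes about a third of the coupling partner in Saturday's and 16.7% in Friday's, so I expect [coupling partner] to fall further in Saturday's and put it above Friday's. Sunday's charges equal amounts, so its feed should fade, and I put Monday's above it. My order is Monday's, Sunday's, Saturday's, Friday's.

The forecast says Saturday's > Sunday's > Friday's > Monday's, with 86% and 68%, on the ground that “The integrated second-order plot works best”.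

The simulation gives Monday's > Sunday's > Saturday's > Friday's, with 80.3% and 52.9%.

    starting material + coupling partner → target, rate k1*[starting material]*[coupling partner]^0.5 (k = 0.644 /M^0.5/h)
    coupling partner + target → over-reaction product (k = 0.0559 /M/h)
    starting material + target ⇌ idle adduct, settled at all times (K = 1.00 /M)

Friday's ends with 76% of its coupling partner left, which at the ceiling constant makes a target lifetime of 5.90 h, and its 52.9% stands above my lower estimate. The second flask is Friday's read at 10 h, with 72% of the coupling partner left. Over the extra 4.00 h, the ceiling constant at the mean of those two amounts takes 52.9% down to 27.3%, and that flask holds 32.8% of target.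

The numbers in the tables were computed for an exercise; noise was put on by code.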